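**Plan**

1. Isochromene numbering is used: C1H2–O2–C3=C4–C4a=C8a for the pyran, and ring A is C4a–C5–C6–C7–C8–C8a (C8 ketone, C7 carbinol with methyl, C6 carbinol bearing the orsellinate).
2. The retrosynthesis cuts, in this order: O2–C3 (pyran), the O6–acyl ester bond, C5–C6 (ring A), C1–C8a, C4–C4a, C8–C8a and C6–C7.
3. Forward, an open chain C6–C7–C8–C8a(–C1)–C4a(=C5)–C4≡C3–side chain is built from (S)-lactic acid, formaldehyde (twice), propyne and (E)-pent-2-en-4-yn-1-ol. Ring A closes first through C5–C6, the orsellinate is attached, and the 2H-pyran ring closes last.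
4. Enabling feature: C5 is the γ-carbon of the C8 ketone through C8a=C4a, and C6 is a carbinol carbon on the quaternary C7. A C8/C8a/C4a/C5 dienolate can therefore add to a C6 aldehyde, and closing ring A also fixes C8a=C4a with the alkyne cis to C1.
5. Stereochemistry: C7 comes from (S)-lactic acid through its pivalaldehyde acetal; C6 is set from C7 by chelation control in the ring closure; the side-chain E-alkene comes from the enynol.

Key step: step 10

Assumption: compounds 6, 10, 21 and (triisopropylsiloxy)methyl chloride are taken as commercial, and the target SMILES is read as (6R,7R), i.e. O6 and O7 cis on ring A.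

**Route**

Step 1
Reactants: 1 (S)-lactic acid
Product: 2 (2S,5S)-2-tert-butyl-5-methyl-1,3-dioxolan-4-one
Conditions: pivalaldehyde, TsOH·H2O (cat.), H2SO4 (cat.), pentane, reflux (water separator); crystallisation
Reagents that add atoms: pivalaldehyde, CC(C)(C)C=O
Why: Acid-catalysed acetalisation of the α-hydroxy acid gives the dioxolanone; the cis isomer should be purified by crystallisation and stores the lactate chirality in the acetal centre (self-regeneration of stereocentres).

Step 2
Reactants: 2 (2S,5S)-2-tert-butyl-5-methyl-1,3-dioxolan-4-one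
Product: 5 (2S,5R)-2-tert-butyl-5-methyl-5-[(triethylsilyloxy)methyl]-1,3-dioxolan-4-one, via lithium enolate 3 (not isolated), via lithium alkoxide 4 (not isolated)
Conditions: LiN(iPr)2, THF, −78 °C; CH2O (monomeric gas), −78 °C; then Et3SiCl, −78 → 0 °C
Reagents that add atoms: formaldehyde, C=O; chlorotriethylsilane, CC[Si](Cl)(CC)CC
Why: Aldol addition of the dioxolanone enolate to formaldehyde should occur on the face opposite the tert-butyl group, which sets the quaternary centre (later C7, R) with overall retention, and the aldolate is capped in the same flask as its triethylsilyl ether.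

Step 3
Reactants: 5 (2S,5R)-2-tert-butyl-5-methyl-5-[(triethylsilyloxy)methyl]-1,3-dioxolan-4-one; 6 1-propynyllithium
Product: 8 (2R)-2-hydroxy-2-methyl-1-(triethylsilyloxy)hex-4-yn-3-one, via lithium hemiketal alkoxide 7 (not isolated)
Conditions: THF, −78 °C; then AcOH, −78 °C → rt
Reagents that add atoms: none
Why: Acetylide addition to the activated lactone carbonyl (later C8) should stop at the tetrahedral alkoxide at low temperature; on protonation it collapses to the ynone and expels pivalaldehyde, which frees the tertiary C7 hydroxyl.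

Step 4
Reactants: 8 (2R)-2-hydroxy-2-methyl-1-(triethylsilyloxy)hex-4-yn-3-one
Product: 9 (2R)-2-methyl-1-(triethylsilyloxy)-2-{[(triisopropylsilyl)oxy]methoxy}hex-4-yn-3-one
Conditions: (iPr)3SiOCH2Cl, iPr2NEt, ClCH2CH2Cl, 45 °C
Reagents that add atoms: (triisopropylsiloxy)methyl chloride, ClCO[Si](C(C)C)(C(C)C)C(C)C
Why: O-Alkylation of the tertiary alcohol with the chloromethyl ether installs a formaldehyde-acetal group on O7 that can chelate a metal in step 10 and is later removed by fluoride.

Step 5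
Reactants: 10 (E)-pent-2-en-4-yn-1-ol
Product: 11 triisopropyl{[(2E)-pent-2-en-4-yn-1-yl]oxy}silane
Conditions: (iPr)3SiCl, imidazole, CH2Cl2, rt
Reagents that add atoms: chlorotriisopropylsilane, CC(C)[Si](Cl)(C(C)C)C(C)C
Why: Standard silylation of the primary allylic alcohol; the triisopropylsilyl ether should survive the later acidic removal of the triethylsilyl group.

Step 6
Reactants: 9 (2R)-2-methyl-1-(triethylsilyloxy)-2-{[(triisopropylsilyl)oxy]methoxy}hex-4-yn-3-one; 11 triisopropyl{[(2E)-pent-2-en-4-yn-1-yl]oxy}silane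
Product: 12 (2R,4E,8E)-2,5-dimethyl-1-(triethylsilyloxy)-10-(triisopropylsilyloxy)-2-{[(triisopropylsilyl)oxy]methoxy}deca-4,8-dien-6-yn-3-one
Conditions: Pd(OAc)2 (cat.), tris(2,6-dimethoxyphenyl)phosphine (cat.), THF, rt
Reagents that add atoms: none
Why: Palladium-catalysed addition of the terminal alkyne C–H across the electron-poor ynone (donor–acceptor alkyne cross-coupling) should place the alkynyl group on the β-carbon C4a and hydrogen on C8a; the alkene geometry is of no consequence because it is erased in the next step.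

Step 7
Reactants: 12 (2R,4E,8E)-2,5-dimethyl-1-(triethylsilyloxy)-10-(triisopropylsilyloxy)-2-{[(triisopropylsilyl)oxy]methoxy}deca-4,8-dien-6-yn-3-one
Product: 15 (2R,8E)-2-methyl-5-methylidene-1-(triethylsilyloxy)-10-(triisopropylsilyloxy)-4-[(triisopropylsilyloxy)methyl]-2-{[(triisopropylsilyl)oxy]methoxy}dec-8-en-6-yn-3-one (C8a epimers), via lithium dienolate 13 (not isolated), via lithium alkoxide 14 (not isolated)
Conditions: LiN(iPr)2, THF, −78 °C; CH2O (monomeric gas), −78 °C; then (iPr)3SiOTf, −78 °C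
Reagents that add atoms: formaldehyde, C=O; triisopropylsilyl trifluoromethanesulfonate, CC(C)[Si](OS(=O)(=O)C(F)(F)F)(C(C)C)C(C)C
Why: γ-Deprotonation of the β-methyl enone (C7 is quaternary, so there is no α'-hydrogen) gives a dienolate that should add to formaldehyde at its α-carbon C8a (deconjugative aldol addition), installing C1; the alkoxide is capped in the flask and the new C8a centre is lost again in step 10.

Step 8
Reactants: 15 (2R,8E)-2-methyl-5-methylidene-1-(triethylsilyloxy)-10-(triisopropylsilyloxy)-4-[(triisopropylsilyloxy)methyl]-2-{[(triisopropylsilyl)oxy]methoxy}dec-8-en-6-yn-3-one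
Product: 16 (2R,8E)-1-hydroxy-2-methyl-5-methylidene-10-(triisopropylsilyloxy)-4-[(triisopropylsilyloxy)methyl]-2-{[(triisopropylsilyl)oxy]methoxy}dec-8-en-6-yn-3-one
Conditions: pyridinium p-toluenesulfonate (cat.), MeOH–CH2Cl2, 0 °C
Reagents that add atoms: none
Why: Acid-catalysed methanolysis should remove the labile triethylsilyl ether chemoselectively in the presence of the triisopropylsilyl ethers and the silyl acetal.

Step 9
Reactants: 16 (2R,8E)-1-hydroxy-2-methyl-5-methylidene-10-(triisopropylsilyloxy)-4-[(triisopropylsilyloxy)methyl]-2-{[(triisopropylsilyl)oxy]methoxy}dec-8-en-6-yn-3-one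
Product: 17 (2R,8E)-2-methyl-5-methylidene-3-oxo-10-(triisopropylsilyloxy)-4-[(triisopropylsilyloxy)methyl]-2-{[(triisopropylsilyl)oxy]methoxy}dec-8-en-6-ynal
Conditions: Dess–Martin periodinane, pyridine, CH2Cl2, 0 °C
Reagents that add atoms: none
Why: Dess–Martin oxidation of the neopentyl-type primary alcohol under buffered, non-aqueous conditions should give the β-keto aldehyde (C6), which cannot enolise towards C7 and is used directly.

Step 10
Reactants: 17 (2R,8E)-2-methyl-5-methylidene-3-oxo-10-(triisopropylsilyloxy)-4-[(triisopropylsilyloxy)methyl]-2-{[(triisopropylsilyl)oxy]methoxy}dec-8-en-6-ynal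
Product: 20 (5R,6R)-5-hydroxy-6-methyl-3-[(3E)-5-(triisopropylsilyloxy)pent-3-en-1-yn-1-yl]-2-[(triisopropylsilyloxy)methyl]-6-{[(triisopropylsilyl)oxy]methoxy}cyclohex-2-en-1-one, via lithium dienolate 18 (not isolated), via lithium aldolate 19 (not isolated)
Conditions: MgBr2·OEt2, Et2O–toluene, −78 °C; then LiN(SiMe3)2, −78 → −40 °C; AcOH quench
Reagents that add atoms: none
Why: Magnesium first binds the aldehyde oxygen and the O7 acetal oxygen of 17, and LiN(SiMe3)2 then removes the doubly activated C8a–H to give the cross-conjugated dienolate 18 (O–C8=C8a–C4a=C5H2), whose γ-terminus C5 adds to the C6 aldehyde to give aldolate 19 and, after the quench, 20. The closest known reaction type is the intramolecular vinylogous aldol addition of an enone-derived metal dienolate to an aldehyde. Ring A closes as a six-membered carbocycle in a 6-(enolendo)-exo-trig mode, and the same closure locks the re-formed C4a=C8a double bond with the alkyne cis to C1, independent of how the precursor was assembled. The new C6 centre is controlled by C7: in the five-membered chelate of the aldehyde and O7 oxygens the tether can deliver C5 only from the C8 side, which should give a chair-like transition state with the C7 methyl and the C6 oxygen equatorial and hence the 6,7-cis (6R) alcohol. The step needs γ- over α-attack and cis over trans selectivity: α-attack at C8a would give a cyclobutanone and is excluded by ring size, the quaternary C7 leaves both carbonyls without an enolisable position on that side so that only one dienolate can form, and the chelating acetal on O7 together with the oxophilic magnesium secures the facial selectivity.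

Step 11
Reactants: 21 orsellinic acid (2,4-dihydroxy-6-methylbenzoic acid)
Product: 22 tert-butyldimethylsilyl 2,4-bis[(tert-butyldimethylsilyl)oxy]-6-methylbenzoate
Conditions: tBuMe2SiCl, imidazole, DMF, rt
Reagents that add atoms: tert-butylchlorodimethylsilane, CC(C)(C)[Si](C)(C)Cl
Why: Exhaustive silylation protects both phenols and gives a silyl ester that can be turned into the acid chloride without free acid.

Step 12
Reactants: 20 (5R,6R)-5-hydroxy-6-methyl-3-[(3E)-5-(triisopropylsilyloxy)pent-3-en-1-yn-1-yl]-2-[(triisopropylsilyloxy)methyl]-6-{[(triisopropylsilyl)oxy]methoxy}cyclohex-2-en-1-one; 22 tert-butyldimethylsilyl 2,4-bis[(tert-butyldimethylsilyl)oxy]-6-methylbenzoate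
Product: 24 (1R,6R)-6-methyl-5-oxo-3-[(3E)-5-(triisopropylsilyloxy)pent-3-en-1-yn-1-yl]-4-[(triisopropylsilyloxy)methyl]-6-{[(triisopropylsilyl)oxy]methoxy}cyclohex-3-en-1-yl 2,4-bis[(tert-butyldimethylsilyl)oxy]-6-methylbenzoate, via 2,4-bis[(tert-butyldimethylsilyl)oxy]-6-methylbenzoyl chloride 23 (not isolated)
Conditions: 22, (COCl)2, DMF (cat.), CH2Cl2, 0 °C → rt, evaporate; then 20, DMAP, Et3N, CH2Cl2, 0 → 40 °C
Reagents that add atoms: none
Why: The silyl ester is converted by oxalyl chloride/DMF into the acid chloride under neutral conditions, and DMAP-catalysed acylation of the only free hydroxyl (secondary C6–OH) should give the orsellinate ester with retention at C6.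

Step 13
Reactants: 24 the fully silylated ester described in step 12
Product: 25 (1R,6R)-6-hydroxy-4-(hydroxymethyl)-3-[(3E)-5-hydroxypent-3-en-1-yn-1-yl]-6-methyl-5-oxocyclohex-3-en-1-yl 2,4-dihydroxy-6-methylbenzoate
Conditions: Bu4NF, AcOH (1:1), THF, 0 °C → rt
Reagents that add atoms: none
Why: Buffered fluoride should cleave all five Si–O bonds; the hemiacetal left on O7 loses formaldehyde, and the acetic acid buffer suppresses base-induced elimination of the C6 ester through deprotonation at C5.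

Step 14
Reactants: 25 (1R,6R)-6-hydroxy-4-(hydroxymethyl)-3-[(3E)-5-hydroxypent-3-en-1-yn-1-yl]-6-methyl-5-oxocyclohex-3-en-1-yl 2,4-dihydroxy-6-methylbenzoate
Product: 26 Entonaemin A
Conditions: Ph3PAuNTf2 (cat.), THF, rt
Reagents that add atoms: none
Why: The alkyne bound to the cationic monovalent gold complex is attacked anti by the C1 hydroxyl in a 6-endo-dig hydroalkoxylation, and protodeauration gives the 2H-pyran; attack at C3 should be favoured because C3 is the δ-carbon of the C8 enone and carries the alkenyl group that stabilises positive charge, and ring A holds C1–OH and the alkyne cis.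

**Compound list**

1 | (S)-lactic acid | C[C@H](O)C(=O)O | starting material
2 | (2S,5S)-2-tert-butyl-5-methyl-1,3-dioxolan-4-one | C[C@@H]1O[C@H](C(C)(C)C)OC1=O | intermediate
3 | lithium enolate of 2 | CC1=C(O[Li])O[C@@H](C(C)(C)C)O1 | intermediate
4 | lithium alkoxide of the 5-hydroxymethyl dioxolanone | C[C@]1(CO[Li])O[C@H](C(C)(C)C)OC1=O | intermediate
5 | (2S,5R)-2-tert-butyl-5-methyl-5-[(triethylsilyloxy)methyl]-1,3-dioxolan-4-one | C[C@]1(CO[Si](CC)(CC)CC)O[C@H](C(C)(C)C)OC1=O | intermediate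
6 | 1-propynyllithium | [Li]C#CC | starting material
7 | lithium hemiketal alkoxide from 5 and 6 (C4 epimers) | C[C@]1(CO[Si](CC)(CC)CC)O[C@H](C(C)(C)C)OC1(O[Li])C#CC | intermediate
8 | (2R)-2-hydroxy-2-methyl-1-(triethylsilyloxy)hex-4-yn-3-one | CC#CC(=O)[C@](C)(O)CO[Si](CC)(CC)CC | intermediate
9 | (2R)-2-methyl-1-(triethylsilyloxy)-2-{[(triisopropylsilyl)oxy]methoxy}hex-4-yn-3-one | CC#CC(=O)[C@](C)(OCO[Si](C(C)C)(C(C)C)C(C)C)CO[Si](CC)(CC)CC | intermediate
10 | (E)-pent-2-en-4-yn-1-ol | C#C/C=C/CO | starting material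
11 | triisopropyl{[(2E)-pent-2-en-4-yn-1-yl]oxy}silane | C#C/C=C/CO[Si](C(C)C)(C(C)C)C(C)C | intermediate
12 | (2R,4E,8E)-2,5-dimethyl-1-(triethylsilyloxy)-10-(triisopropylsilyloxy)-2-{[(triisopropylsilyl)oxy]methoxy}deca-4,8-dien-6-yn-3-one | C/C(C#C/C=C/CO[Si](C(C)C)(C(C)C)C(C)C)=C\C(=O)[C@](C)(OCO[Si](C(C)C)(C(C)C)C(C)C)CO[Si](CC)(CC)CC | intermediate
13 | lithium dienolate of 12 | C=C(C#C/C=C/CO[Si](C(C)C)(C(C)C)C(C)C)C=C(O[Li])[C@](C)(OCO[Si](C(C)C)(C(C)C)C(C)C)CO[Si](CC)(CC)CC | intermediate
14 | lithium alkoxide of the C8a-hydroxymethyl ketone | C=C(C#C/C=C/CO[Si](C(C)C)(C(C)C)C(C)C)C(CO[Li])C(=O)[C@](C)(OCO[Si](C(C)C)(C(C)C)C(C)C)CO[Si](CC)(CC)CC | intermediate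
15 | (2R,8E)-2-methyl-5-methylidene-1-(triethylsilyloxy)-10-(triisopropylsilyloxy)-4-[(triisopropylsilyloxy)methyl]-2-{[(triisopropylsilyl)oxy]methoxy}dec-8-en-6-yn-3-one (C8a epimers) | C=C(C#C/C=C/CO[Si](C(C)C)(C(C)C)C(C)C)C(CO[Si](C(C)C)(C(C)C)C(C)C)C(=O)[C@](C)(OCO[Si](C(C)C)(C(C)C)C(C)C)CO[Si](CC)(CC)CC | intermediate
16 | (2R,8E)-1-hydroxy-2-methyl-5-methylidene-10-(triisopropylsilyloxy)-4-[(triisopropylsilyloxy)methyl]-2-{[(triisopropylsilyl)oxy]methoxy}dec-8-en-6-yn-3-one (C8a epimers) | C=C(C#C/C=C/CO[Si](C(C)C)(C(C)C)C(C)C)C(CO[Si](C(C)C)(C(C)C)C(C)C)C(=O)[C@](C)(OCO[Si](C(C)C)(C(C)C)C(C)C)CO | intermediate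
17 | (2R,8E)-2-methyl-5-methylidene-3-oxo-10-(triisopropylsilyloxy)-4-[(triisopropylsilyloxy)methyl]-2-{[(triisopropylsilyl)oxy]methoxy}dec-8-en-6-ynal (C8a epimers) | C=C(C#C/C=C/CO[Si](C(C)C)(C(C)C)C(C)C)C(CO[Si](C(C)C)(C(C)C)C(C)C)C(=O)[C@](C)(OCO[Si](C(C)C)(C(C)C)C(C)C)C=O | intermediate
18 | lithium dienolate of 17 (held as its MgBr2 chelate) | C=C(C#C/C=C/CO[Si](C(C)C)(C(C)C)C(C)C)C(CO[Si](C(C)C)(C(C)C)C(C)C)=C(O[Li])[C@](C)(OCO[Si](C(C)C)(C(C)C)C(C)C)C=O | intermediate
19 | lithium aldolate of 20 | [Li]O[C@@H]1CC(C#C/C=C/CO[Si](C(C)C)(C(C)C)C(C)C)=C(CO[Si](C(C)C)(C(C)C)C(C)C)C(=O)[C@]1(C)OCO[Si](C(C)C)(C(C)C)C(C)C | intermediate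
20 | (5R,6R)-5-hydroxy-6-methyl-3-[(3E)-5-(triisopropylsilyloxy)pent-3-en-1-yn-1-yl]-2-[(triisopropylsilyloxy)methyl]-6-{[(triisopropylsilyl)oxy]methoxy}cyclohex-2-en-1-one | O[C@@H]1CC(C#C/C=C/CO[Si](C(C)C)(C(C)C)C(C)C)=C(CO[Si](C(C)C)(C(C)C)C(C)C)C(=O)[C@]1(C)OCO[Si](C(C)C)(C(C)C)C(C)C | intermediate
21 | orsellinic acid | Cc1cc(O)cc(O)c1C(=O)O | starting material
22 | tert-butyldimethylsilyl 2,4-bis[(tert-butyldimethylsilyl)oxy]-6-methylbenzoate | Cc1cc(O[Si](C)(C)C(C)(C)C)cc(O[Si](C)(C)C(C)(C)C)c1C(=O)O[Si](C)(C)C(C)(C)C | intermediate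
23 | 2,4-bis[(tert-butyldimethylsilyl)oxy]-6-methylbenzoyl chloride | Cc1cc(O[Si](C)(C)C(C)(C)C)cc(O[Si](C)(C)C(C)(C)C)c1C(=O)Cl | intermediate
24 | (1R,6R)-6-methyl-5-oxo-3-[(3E)-5-(triisopropylsilyloxy)pent-3-en-1-yn-1-yl]-4-[(triisopropylsilyloxy)methyl]-6-{[(triisopropylsilyl)oxy]methoxy}cyclohex-3-en-1-yl 2,4-bis[(tert-butyldimethylsilyl)oxy]-6-methylbenzoate | Cc1cc(O[Si](C)(C)C(C)(C)C)cc(O[Si](C)(C)C(C)(C)C)c1C(=O)O[C@@H]1CC(C#C/C=C/CO[Si](C(C)C)(C(C)C)C(C)C)=C(CO[Si](C(C)C)(C(C)C)C(C)C)C(=O)[C@]1(C)OCO[Si](C(C)C)(C(C)C)C(C)C | intermediate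
25 | (1R,6R)-6-hydroxy-4-(hydroxymethyl)-3-[(3E)-5-hydroxypent-3-en-1-yn-1-yl]-6-methyl-5-oxocyclohex-3-en-1-yl 2,4-dihydroxy-6-methylbenzoate | Cc1cc(O)cc(O)c1C(=O)O[C@@H]1CC(C#C/C=C/CO)=C(CO)C(=O)[C@]1(C)O | intermediate
26 | Entonaemin A | Cc1cc(O)cc(O)c1C(=O)O[C@@H]1CC2=C(COC(/C=C/CO)=C2)C(=O)[C@]1(C)O | target

**Step count and risks**

Total steps: 14. Longest linear sequence: 12 (steps 1–4, 6–10, 12–14).

Step 10. The risks are poor facial selectivity (a non-chelated, dipole-controlled approach would give the 6-epimer), formation of the dienolate geometric isomer that cannot reach the aldehyde, and base-induced loss of the formyl group from the β-keto aldehyde. The fallback sets out from 17 and closes the ring without base, as a Lewis-acid-mediated carbonyl-ene (Prins-type) cyclisation. SnCl4 in CH2Cl2 at −78 °C chelates the aldehyde and O7 acetal oxygens, the 1,1-disubstituted C4a=C5H2 alkene attacks C6 through C5, and the proton on C8a is lost to give the conjugated enone. This leads directly to 20, where the route is rejoined; no compound outside the list is formed (entry F0).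

Step 14. The risk is attack of the hydroxyl at the wrong alkyne carbon (5-exo-dig closure at C4, leading to an alkylidene dihydrofuran) or slow turnover in the presence of five free hydroxyls. The fallback sets out from 25 and replaces π-acid activation by conjugate addition. Pyrrolidine in THF at 0 °C should add to the alkyne at C3, the δ-position of the C8 enone, to give (1R,6R)-6-hydroxy-4-(hydroxymethyl)-3-[(3E)-5-hydroxy-2-(pyrrolidin-1-yl)penta-1,3-dien-1-yl]-6-methyl-5-oxocyclohex-3-en-1-yl 2,4-dihydroxy-6-methylbenzoate F1. Warming with AcOH in THF then lets the C1 hydroxyl add to C3 and expel pyrrolidine (exchange of a vinylogous amide for a vinylogous ester), which gives 26.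

Step 12. The risk is slow acylation of the hindered secondary alcohol next to the quaternary C7 by a 2,6-disubstituted aroyl chloride, with decomposition of the acid chloride or loss of aryl silyl groups on prolonged heating. The fallback sets out from 21 and 20 and uses ring-opening transesterification instead of an acid chloride. Acetone with (CF3CO)2O and CF3CO2H converts 21 into 7-hydroxy-2,2,5-trimethyl-4H-1,3-benzodioxin-4-one F2. Silylation (tBuMe2SiCl, imidazole) gives 7-[(tert-butyldimethylsilyl)oxy]-2,2,5-trimethyl-4H-1,3-benzodioxin-4-one F3. Alcohol 20 is converted with NaN(SiMe3)2 in THF at 0 °C into the sodium alkoxide of 20 F4, which opens F3 at the carbonyl with loss of acetone to give the 4-[(tert-butyldimethylsilyl)oxy]-2-hydroxy-6-methylbenzoate of 20 F5. Bu4NF/AcOH then removes all silyl groups and gives 25, where the route is rejoined.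

Further compounds
F0 | step 10 | none | none
F1 | step 14 | (1R,6R)-6-hydroxy-4-(hydroxymethyl)-3-[(3E)-5-hydroxy-2-(pyrrolidin-1-yl)penta-1,3-dien-1-yl]-6-methyl-5-oxocyclohex-3-en-1-yl 2,4-dihydroxy-6-methylbenzoate | Cc1cc(O)cc(O)c1C(=O)O[C@@H]1CC(C=C(/C=C/CO)N2CCCC2)=C(CO)C(=O)[C@]1(C)O
F2 | step 12 | 7-hydroxy-2,2,5-trimethyl-4H-1,3-benzodioxin-4-one | Cc1cc(O)cc2OC(C)(C)OC(=O)c12
F3 | step 12 | 7-[(tert-butyldimethylsilyl)oxy]-2,2,5-trimethyl-4H-1,3-benzodioxin-4-one | Cc1cc(O[Si](C)(C)C(C)(C)C)cc2OC(C)(C)OC(=O)c12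
F4 | step 12 | sodium alkoxide of 20 | [Na]O[C@@H]1CC(C#C/C=C/CO[Si](C(C)C)(C(C)C)C(C)C)=C(CO[Si](C(C)C)(C(C)C)C(C)C)C(=O)[C@]1(C)OCO[Si](C(C)C)(C(C)C)C(C)C
F5 | step 12 | (1R,6R)-6-methyl-5-oxo-3-[(3E)-5-(triisopropylsilyloxy)pent-3-en-1-yn-1-yl]-4-[(triisopropylsilyloxy)methyl]-6-{[(triisopropylsilyl)oxy]methoxy}cyclohex-3-en-1-yl 4-[(tert-butyldimethylsilyl)oxy]-2-hydroxy-6-methylbenzoate | Cc1cc(O[Si](C)(C)C(C)(C)C)cc(O)c1C(=O)O[C@@H]1CC(C#C/C=C/CO[Si](C(C)C)(C(C)C)C(C)C)=C(CO[Si](C(C)C)(C(C)C)C(C)C)C(=O)[C@]1(C)OCO[Si](C(C)C)(C(C)C)C(C)C
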